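The 14-membered ring (numbered C1 = acetoxy carbon, through the C2=C3 olefin, C6, the C8=C9 olefin, C10, C11 and the oxirane carbons C12, C13 to C14) is closed between C10 and C11, the two methylenes lying between the Z-trisubstituted C8=C9 olefin and the oxirane. Each is carried as a terminal vinyl carbon, one on a 1,3-diene at C9, the other on a vinyl oxirane at C12, so ring-closing metathesis joins them as C10=C11 in one operation and both olefin geometries converge on the target after diimide reduction. The open-chain precursor comes from (R)-α-terpineol; a dihydropyranone ring sets C1 and relays it to the oxirane.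

Key step: step 14

Remark: ring atoms are numbered as in the overview throughout; C15 is the carbinol carbon of the 2-hydroxypropan-2-yl group.
Assumption: in step 9 the sense of induction with dienolate 14 is to be established on the first run. In the fallback through F3, (R)-Tol-BINAP is taken to direct the dioxinone dienolate to the Si face of aldehyde 12; if the catalyst shows the opposite sense, (S)-Tol-BINAP is used.

Step 1
Reactants: 1 (R)-α-terpineol, 2-[(1R)-4-methylcyclohex-3-en-1-yl]propan-2-ol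
Product: 2 triethyl({2-[(1R)-4-methylcyclohex-3-en-1-yl]propan-2-yl}oxy)silane
Conditions: Et3SiOTf, 2,6-lutidine, CH2Cl2, −78 °C → 0 °C
Reagents that add atoms: triethylsilyl trifluoromethanesulfonate, CC[Si](CC)(CC)OS(=O)(=O)C(F)(F)F
Why: Silyl ether protection of the hindered tertiary alcohol with the silyl triflate should mask the hydroxyl so that the aldehyde released in step 2 cannot close to a lactol.

Step 2
Reactants: 2 triethyl({2-[(1R)-4-methylcyclohex-3-en-1-yl]propan-2-yl}oxy)silane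
Product: 4 (3R)-6-oxo-3-[2-(triethylsilyloxy)propan-2-yl]heptanal, via secondary ozonide 3 (not isolated)
Conditions: O3, CH2Cl2, −78 °C; then PPh3, −78 °C → rt
Reagents that add atoms: ozone, [O-][O+]=O
Why: Ozonolysis of the only olefin with reductive work-up should open the ring to the methyl ketone (C3) and the aldehyde (C8) without touching the stereocentre, which becomes C6.

Step 3
Reactants: 4 (3R)-6-oxo-3-[2-(triethylsilyloxy)propan-2-yl]heptanal
Product: 5 (5R,7Z)-8-iodo-5-[2-(triethylsilyloxy)propan-2-yl]non-7-en-2-one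
Conditions: EtPPh3I, n-BuLi, THF, rt; I2, −78 °C; NaN(SiMe3)2, −20 °C; then 4, −78 °C
Reagents that add atoms: ethyltriphenylphosphonium iodide, CC[P+](c1ccccc1)(c1ccccc1)c1ccccc1.[I-]; iodine, II
Why: Stork–Zhao-type Wittig olefination with the α-iodoethylidene ylide should take the aldehyde in preference to the methyl ketone at −78 °C and place iodine cis to the chain, which fixes the later Z geometry of C8=C9.

Step 4
Reactants: 5 (5R,7Z)-8-iodo-5-[2-(triethylsilyloxy)propan-2-yl]non-7-en-2-one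
Product: 6 (5R,7Z)-8-methyl-5-[2-(triethylsilyloxy)propan-2-yl]deca-7,9-dien-2-one
Conditions: CH2=CHSnBu3, Pd(PPh3)4 (5 mol %), CuI (10 mol %), DMF, 40 °C
Reagents that add atoms: tributyl(vinyl)stannane, C=C[Sn](CCCC)(CCCC)CCCC
Why: Stille coupling proceeds with retention at the alkenyl iodide, so the vinyl group (C10 and its sacrificial CH2) should end cis to C7 and give the Z-configured 1,3-diene.

Step 5
Reactants: 6 (5R,7Z)-8-methyl-5-[2-(triethylsilyloxy)propan-2-yl]deca-7,9-dien-2-one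
Product: 8 triethyl({2-[(3Z,6R)-3-methyldeca-1,3-dien-9-yn-6-yl]propan-2-yl}oxy)silane, via enol phosphate 7 (not isolated)
Conditions: LiN(i-Pr)2 (1.1 equiv), THF, −78 °C; ClP(O)(OEt)2, −78 °C → rt; then LiN(i-Pr)2 (2.3 equiv), −78 °C → rt
Reagents that add atoms: none
Why: Kinetic deprotonation at the methyl group, O-phosphorylation and base-induced elimination of the enol phosphate (ketone-to-alkyne conversion) should give the terminal alkyne, the diene and the silyl ether being inert to the amide base.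

Step 6
Reactants: 8 triethyl({2-[(3Z,6R)-3-methyldeca-1,3-dien-9-yn-6-yl]propan-2-yl}oxy)silane
Product: 11 (2E,6R,8Z)-3,9-dimethyl-6-[2-(triethylsilyloxy)propan-2-yl]undeca-2,8,10-trien-1-ol, via alkenylalane 9 (not isolated), via lithium alkenylaluminate 10 (not isolated)
Conditions: Me3Al, Cp2ZrCl2 (20 mol %), CH2Cl2, 0 °C → rt; then n-BuLi, THF, −78 °C; (CH2O)n, −78 °C → rt; aq. Rochelle salt
Reagents that add atoms: trimethylaluminium, C[Al](C)C; paraformaldehyde (as formaldehyde), C=O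
Why: Zirconium-catalysed syn-carboalumination (Negishi carboalumination) adds methyl to the internal and aluminium to the terminal alkyne carbon, and hydroxymethylation of the aluminate with formaldehyde occurs with retention, which should fix the E geometry of C2=C3.

Step 7
Reactants: 11 (2E,6R,8Z)-3,9-dimethyl-6-[2-(triethylsilyloxy)propan-2-yl]undeca-2,8,10-trien-1-ol
Product: 12 (2E,6R,8Z)-3,9-dimethyl-6-[2-(triethylsilyloxy)propan-2-yl]undeca-2,8,10-trienal
Conditions: MnO2, CH2Cl2, rt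
Reagents that add atoms: none
Why: Allylic oxidation with MnO2 is selective for the allylic alcohol and should give the E-enal (C1 aldehyde) without olefin isomerisation.

Step 8
Reactants: 13 methyl 3-methylbut-2-enoate
Product: 14 [(1-methoxy-3-methylbuta-1,3-dien-1-yl)oxy]trimethylsilane
Conditions: LiN(i-Pr)2, THF, −78 °C; Me3SiCl, −78 °C → rt
Reagents that add atoms: chlorotrimethylsilane, C[Si](C)(C)Cl
Why: γ-Deprotonation of the senecioate and O-silylation of the dienolate (silyl ketene acetal formation) should give the vinylogous nucleophile that carries C11–C14 and the C13 methyl.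

Step 9
Reactants: 12 (2E,6R,8Z)-3,9-dimethyl-6-[2-(triethylsilyloxy)propan-2-yl]undeca-2,8,10-trienal; 14 [(1-methoxy-3-methylbuta-1,3-dien-1-yl)oxy]trimethylsilane
Product: 17 (6S)-6-[(1E,5R,7Z)-5-(2-hydroxypropan-2-yl)-2,8-dimethyldeca-1,7,9-trien-1-yl]-4-methyl-5,6-dihydro-2H-pyran-2-one, via trimethylsilyl aldol adduct 15 (not isolated), via triethylsilyl lactone 16 (not isolated)
Conditions: Cu(OTf)2 (10 mol %), Tol-BINAP (11 mol %, enantiomer giving the (6S)-lactone), Bu4N[Ph3SiF2] (20 mol %), THF, −78 °C → rt; then Bu4NF, THF, rt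
Reagents that add atoms: none
Why: Copper fluoride/Tol-BINAP-catalysed vinylogous Mukaiyama aldol addition should occur at the γ-carbon on the Si face of the enal (catalyst control) to set C1 as S, after which fluoride frees the alkoxide for lactonisation onto the Z-enoate and removes the triethylsilyl group.

Step 10
Reactants: 17 (6S)-6-[(1E,5R,7Z)-5-(2-hydroxypropan-2-yl)-2,8-dimethyldeca-1,7,9-trien-1-yl]-4-methyl-5,6-dihydro-2H-pyran-2-one
Product: 18 (1R,4S,6R)-4-[(1E,5R,7Z)-5-(2-hydroxypropan-2-yl)-2,8-dimethyldeca-1,7,9-trien-1-yl]-6-methyl-3,7-dioxabicyclo[4.1.0]heptan-2-one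
Conditions: H2O2 (30 % aq.), NaOH (cat.), MeOH, 0 °C
Reagents that add atoms: hydrogen peroxide, OO
Why: In this Weitz–Scheffer nucleophilic epoxidation the hydroperoxide should add to C13 of the unsaturated lactone anti to the C1 side chain and close on the same face, so the cis-fused oxirane forms trans to that substituent, which is the (12S,13R) configuration of the target.

Step 11
Reactants: 18 (1R,4S,6R)-4-[(1E,5R,7Z)-5-(2-hydroxypropan-2-yl)-2,8-dimethyldeca-1,7,9-trien-1-yl]-6-methyl-3,7-dioxabicyclo[4.1.0]heptan-2-one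
Product: 19 (1R,4S,6R)-4-[(1E,5R,7Z)-5-(2-hydroxypropan-2-yl)-2,8-dimethyldeca-1,7,9-trien-1-yl]-6-methyl-3,7-dioxabicyclo[4.1.0]heptan-2-ol (anomeric mixture)
Conditions: i-Bu2AlH (2.3 equiv), CH2Cl2, −78 °C; aq. Rochelle salt
Reagents that add atoms: none
Why: Hydride reduction of a lactone with i-Bu2AlH at −78 °C should stop at the lactol because the tetrahedral aluminate is stable, which unmasks C11 at the aldehyde level while the oxirane survives.

Step 12
Reactants: 19 (1R,4S,6R)-4-[(1E,5R,7Z)-5-(2-hydroxypropan-2-yl)-2,8-dimethyldeca-1,7,9-trien-1-yl]-6-methyl-3,7-dioxabicyclo[4.1.0]heptan-2-ol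
Product: 20 (2S,3E,7R,9Z)-1-[(2R,3S)-3-ethenyl-2-methyloxiran-2-yl]-7-(2-hydroxypropan-2-yl)-4,10-dimethyldodeca-3,9,11-trien-2-ol
Conditions: Ph3PCH3Br, KN(SiMe3)2 (4 equiv each), THF, 0 °C; then 19, 0 °C → rt
Reagents that add atoms: methyltriphenylphosphonium bromide, C[P+](c1ccccc1)(c1ccccc1)c1ccccc1.[Br-]
Why: Wittig methylenation of the lactol through its open hydroxy-aldehyde form should give the vinyl oxirane and free the C1 hydroxyl, the oxirane carbon next to the aldehyde not being epimerisable.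

Step 13
Reactants: 20 (2S,3E,7R,9Z)-1-[(2R,3S)-3-ethenyl-2-methyloxiran-2-yl]-7-(2-hydroxypropan-2-yl)-4,10-dimethyldodeca-3,9,11-trien-2-ol
Product: 21 (2S,3E,7R,9Z)-1-[(2R,3S)-3-ethenyl-2-methyloxiran-2-yl]-7-(2-hydroxypropan-2-yl)-4,10-dimethyldodeca-3,9,11-trien-2-yl acetate
Conditions: Ac2O, pyridine, DMAP (cat.), CH2Cl2, 0 °C
Reagents that add atoms: acetic anhydride, CC(=O)OC(C)=O
Why: DMAP-catalysed acylation should acetylate the secondary allylic hydroxyl selectively, the tertiary hydroxyl being too hindered to react at 0 °C.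

Step 14
Reactants: 21 (2S,3E,7R,9Z)-1-[(2R,3S)-3-ethenyl-2-methyloxiran-2-yl]-7-(2-hydroxypropan-2-yl)-4,10-dimethyldodeca-3,9,11-trien-2-yl acetate
Product: 22 (1R,3S,4E,8R,10Z,14S)-8-(2-hydroxypropan-2-yl)-1,5,11-trimethyl-15-oxabicyclo[12.1.0]pentadeca-4,10,12-trien-3-yl acetate (mixture of 12E and 12Z)
Conditions: second-generation Grubbs catalyst RuCl2(=CHPh)(H2IMes)(PCy3) (10 mol %), 1,4-benzoquinone (20 mol %), toluene (1 mM), 60 °C
Reagents that add atoms: none
Why: In this ring-closing metathesis the ruthenium alkylidene should load on one of the two monosubstituted vinyl groups, pass through a metallacyclobutane with the other and expel ethylene, forming the C10=C11 bond. The closest known reactions are diene–ene macrocyclic ring-closing metathesis to conjugated macrocyclic dienes and metathesis of vinyl oxiranes. The 14-membered carbocycle is closed between two terminal vinyl carbons as an endocyclic olefin. No stereocentre is formed, and the geometry of C10=C11 is immaterial because step 15 saturates this bond. The step needs the two monosubstituted olefins to react in preference to the trisubstituted C2=C3 and C8=C9 olefins and ring closure to win over oligomerisation; the low metathesis reactivity of trisubstituted olefins, high dilution and the turns imposed by the Z-C8=C9 unit and the cis-oxirane should secure both.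

Step 15
Reactants: 22 (1R,3S,4E,8R,10Z,14S)-8-(2-hydroxypropan-2-yl)-1,5,11-trimethyl-15-oxabicyclo[12.1.0]pentadeca-4,10,12-trien-3-yl acetate
Product: 23 (1R,3S,4E,8R,10Z,14S)-8-(2-hydroxypropan-2-yl)-1,5,11-trimethyl-15-oxabicyclo[12.1.0]pentadeca-4,10-dien-3-yl acetate (CNP0254503.1)
Conditions: 2-nitrobenzenesulfonylhydrazide, Et3N, CH2Cl2, rt
Reagents that add atoms: none
Why: Diimide reduction transfers H2 concertedly to the least substituted olefin, so the 1,2-disubstituted C10=C11 bond should be saturated in preference to the two trisubstituted olefins, with the oxirane, the allylic acetate and the tertiary alcohol untouched.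

Compound list
1 | (R)-α-terpineol, 2-[(1R)-4-methylcyclohex-3-en-1-yl]propan-2-ol | CC1=CC[C@@H](CC1)C(C)(C)O | starting material
2 | triethyl({2-[(1R)-4-methylcyclohex-3-en-1-yl]propan-2-yl}oxy)silane | CC1=CC[C@@H](CC1)C(C)(C)O[Si](CC)(CC)CC | intermediate
3 | secondary ozonide (1,2,4-trioxolane) of 2 | CC12OC(C[C@@H](CC1)C(C)(C)O[Si](CC)(CC)CC)OO2 | intermediate
4 | (3R)-6-oxo-3-[2-(triethylsilyloxy)propan-2-yl]heptanal | CC(=O)CC[C@H](CC=O)C(C)(C)O[Si](CC)(CC)CC | intermediate
5 | (5R,7Z)-8-iodo-5-[2-(triethylsilyloxy)propan-2-yl]non-7-en-2-one | CC(=O)CC[C@H](C/C=C(/C)I)C(C)(C)O[Si](CC)(CC)CC | intermediate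
6 | (5R,7Z)-8-methyl-5-[2-(triethylsilyloxy)propan-2-yl]deca-7,9-dien-2-one | CC(=O)CC[C@H](C/C=C(/C)C=C)C(C)(C)O[Si](CC)(CC)CC | intermediate
7 | diethyl (5R,7Z)-8-methyl-5-[2-(triethylsilyloxy)propan-2-yl]deca-1,7,9-trien-2-yl phosphate | C=C(OP(=O)(OCC)OCC)CC[C@H](C/C=C(/C)C=C)C(C)(C)O[Si](CC)(CC)CC | intermediate
8 | triethyl({2-[(3Z,6R)-3-methyldeca-1,3-dien-9-yn-6-yl]propan-2-yl}oxy)silane | C#CCC[C@H](C/C=C(/C)C=C)C(C)(C)O[Si](CC)(CC)CC | intermediate
9 | dimethyl[(1E,5R,7Z)-2,8-dimethyl-5-[2-(triethylsilyloxy)propan-2-yl]deca-1,7,9-trien-1-yl]alane | C[Al](C)/C=C(\C)CC[C@H](C/C=C(/C)C=C)C(C)(C)O[Si](CC)(CC)CC | intermediate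
10 | lithium butyl(dimethyl)[(1E,5R,7Z)-2,8-dimethyl-5-[2-(triethylsilyloxy)propan-2-yl]deca-1,7,9-trien-1-yl]aluminate | [Li+].CCCC[Al-](C)(C)/C=C(\C)CC[C@H](C/C=C(/C)C=C)C(C)(C)O[Si](CC)(CC)CC | intermediate
11 | (2E,6R,8Z)-3,9-dimethyl-6-[2-(triethylsilyloxy)propan-2-yl]undeca-2,8,10-trien-1-ol | OC/C=C(\C)CC[C@H](C/C=C(/C)C=C)C(C)(C)O[Si](CC)(CC)CC | intermediate
12 | (2E,6R,8Z)-3,9-dimethyl-6-[2-(triethylsilyloxy)propan-2-yl]undeca-2,8,10-trienal | O=C/C=C(\C)CC[C@H](C/C=C(/C)C=C)C(C)(C)O[Si](CC)(CC)CC | intermediate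
13 | methyl 3-methylbut-2-enoate | COC(=O)C=C(C)C | starting material
14 | [(1-methoxy-3-methylbuta-1,3-dien-1-yl)oxy]trimethylsilane | COC(=CC(C)=C)O[Si](C)(C)C | intermediate
15 | methyl (2Z,5S,6E,10R,12Z)-3,7,13-trimethyl-10-[2-(triethylsilyloxy)propan-2-yl]-5-(trimethylsilyloxy)pentadeca-2,6,12,14-tetraenoate | COC(=O)/C=C(/C)C[C@H](O[Si](C)(C)C)/C=C(\C)CC[C@H](C/C=C(/C)C=C)C(C)(C)O[Si](CC)(CC)CC | intermediate
16 | (6S)-6-[(1E,5R,7Z)-2,8-dimethyl-5-[2-(triethylsilyloxy)propan-2-yl]deca-1,7,9-trien-1-yl]-4-methyl-5,6-dihydro-2H-pyran-2-one | CC1=CC(=O)O[C@@H](C1)/C=C(\C)CC[C@H](C/C=C(/C)C=C)C(C)(C)O[Si](CC)(CC)CC | intermediate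
17 | (6S)-6-[(1E,5R,7Z)-5-(2-hydroxypropan-2-yl)-2,8-dimethyldeca-1,7,9-trien-1-yl]-4-methyl-5,6-dihydro-2H-pyran-2-one | CC1=CC(=O)O[C@@H](C1)/C=C(\C)CC[C@H](C/C=C(/C)C=C)C(C)(C)O | intermediate
18 | (1R,4S,6R)-4-[(1E,5R,7Z)-5-(2-hydroxypropan-2-yl)-2,8-dimethyldeca-1,7,9-trien-1-yl]-6-methyl-3,7-dioxabicyclo[4.1.0]heptan-2-one | C[C@@]12C[C@@H](/C=C(\C)CC[C@H](C/C=C(/C)C=C)C(C)(C)O)OC(=O)[C@@H]1O2 | intermediate
19 | (1R,4S,6R)-4-[(1E,5R,7Z)-5-(2-hydroxypropan-2-yl)-2,8-dimethyldeca-1,7,9-trien-1-yl]-6-methyl-3,7-dioxabicyclo[4.1.0]heptan-2-ol | C[C@@]12C[C@@H](/C=C(\C)CC[C@H](C/C=C(/C)C=C)C(C)(C)O)OC(O)[C@@H]1O2 | intermediate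
20 | (2S,3E,7R,9Z)-1-[(2R,3S)-3-ethenyl-2-methyloxiran-2-yl]-7-(2-hydroxypropan-2-yl)-4,10-dimethyldodeca-3,9,11-trien-2-ol | C=C[C@@H]1O[C@]1(C)C[C@H](O)/C=C(\C)CC[C@H](C/C=C(/C)C=C)C(C)(C)O | intermediate
21 | (2S,3E,7R,9Z)-1-[(2R,3S)-3-ethenyl-2-methyloxiran-2-yl]-7-(2-hydroxypropan-2-yl)-4,10-dimethyldodeca-3,9,11-trien-2-yl acetate | C=C[C@@H]1O[C@]1(C)C[C@H](OC(C)=O)/C=C(\C)CC[C@H](C/C=C(/C)C=C)C(C)(C)O | intermediate
22 | (1R,3S,4E,8R,10Z,14S)-8-(2-hydroxypropan-2-yl)-1,5,11-trimethyl-15-oxabicyclo[12.1.0]pentadeca-4,10,12-trien-3-yl acetate | CC(=O)O[C@@H]1/C=C(\C)CC[C@@H](C(C)(C)O)C/C=C(/C)C=C[C@@H]2O[C@]2(C)C1 | intermediate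
23 | (1R,3S,4E,8R,10Z,14S)-8-(2-hydroxypropan-2-yl)-1,5,11-trimethyl-15-oxabicyclo[12.1.0]pentadeca-4,10-dien-3-yl acetate | CC(=O)O[C@@H]1/C=C(\C)CC[C@@H](C(C)(C)O)C/C=C(/C)CC[C@@H]2O[C@]2(C)C1 | target

Total step count: 15 steps. Longest linear sequence: 14 steps (1 to 23 through steps 1–7 and 9–15; step 8 prepares dienolate 14).

Steps most likely to fail

Step 14 (ring-closing metathesis). The ring closure may lose to intermolecular metathesis, or the catalyst may load unproductively on the diene terminus as a stabilised vinylcarbene so that the oxirane-side olefin is never engaged. The fallback steers initiation to C11 with a relay tether and sets out from lactol 19. Wittig reaction of 19 with the ylide of (hex-5-en-1-yl)triphenylphosphonium bromide (KN(SiMe3)2, THF) should give the heptadienyl oxirane alcohol F1, and acetylation as in step 13 its acetate F2. With the same ruthenium catalyst the metal should load on the unhindered tether olefin, expel cyclopentene to place the alkylidene on C11 and then close onto the diene terminus. The fallback comes back to the route at macrocycle 22.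

Step 9 (vinylogous aldol and lactonisation). Enantiofacial control on the β,β-disubstituted enal may be poor, or lactonisation may fail if the aldolate forms with the E-enoate geometry. The fallback builds the lactone first and introduces the C13 methyl afterwards, setting out from enal 12. The copper fluoride/(R)-Tol-BINAP catalyst with [(2,2-dimethyl-4-methylidene-4H-1,3-dioxin-6-yl)oxy]trimethylsilane, the substrate class for which this catalyst is best established, should give the hydroxy dioxinone F3. Heating in toluene at 110 °C should release acetone and trap the acylketene with the C1 hydroxyl to give the keto lactone F4. Triflation (Tf2O, Et3N, CH2Cl2, −78 °C) should give the enol triflate F5, and Me2CuLi (THF, −78 °C) should replace the triflate by methyl. The fallback comes back to the route at triethylsilyl lactone 16, which Bu4NF converts to 17 as in step 9.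

Step 3 (iodo-olefination). Enolisation of, or addition to, the methyl ketone may compete, and Z selectivity may erode. The fallback uses a carbonyl-stabilised Z-selective olefination and sets out from keto aldehyde 4. Still–Gennari olefination with ethyl 2-[bis(2,2,2-trifluoroethoxy)phosphoryl]propanoate (KN(SiMe3)2, 18-crown-6, THF, −78 °C) should give the Z-enoate F6. Reduction with i-Bu2AlH should give the diol F7, MnO2 should oxidise only the allylic alcohol to the Z-enal F8, and Wittig methylenation should give the dienol F9. Dess–Martin oxidation of the secondary alcohol comes back to the route at diene ketone 6, which also replaces step 4.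

Further compounds
F1 | step 14 | (2S,3E,7R,9Z)-1-[(2R,3S)-3-[(1Z)-hepta-1,6-dien-1-yl]-2-methyloxiran-2-yl]-7-(2-hydroxypropan-2-yl)-4,10-dimethyldodeca-3,9,11-trien-2-ol | C=CCCC/C=C\[C@@H]1O[C@]1(C)C[C@H](O)/C=C(\C)CC[C@H](C/C=C(/C)C=C)C(C)(C)O
F2 | step 14 | (2S,3E,7R,9Z)-1-[(2R,3S)-3-[(1Z)-hepta-1,6-dien-1-yl]-2-methyloxiran-2-yl]-7-(2-hydroxypropan-2-yl)-4,10-dimethyldodeca-3,9,11-trien-2-yl acetate | C=CCCC/C=C\[C@@H]1O[C@]1(C)C[C@H](OC(C)=O)/C=C(\C)CC[C@H](C/C=C(/C)C=C)C(C)(C)O
F3 | step 9 | 6-[(2S,3E,7R,9Z)-2-hydroxy-4,10-dimethyl-7-[2-(triethylsilyloxy)propan-2-yl]dodeca-3,9,11-trien-1-yl]-2,2-dimethyl-4H-1,3-dioxin-4-one | CC1(C)OC(=O)C=C(O1)C[C@H](O)/C=C(\C)CC[C@H](C/C=C(/C)C=C)C(C)(C)O[Si](CC)(CC)CC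
F4 | step 9 | (6S)-6-[(1E,5R,7Z)-2,8-dimethyl-5-[2-(triethylsilyloxy)propan-2-yl]deca-1,7,9-trien-1-yl]oxane-2,4-dione | O=C1CC(=O)O[C@@H](C1)/C=C(\C)CC[C@H](C/C=C(/C)C=C)C(C)(C)O[Si](CC)(CC)CC
F5 | step 9 | (2S)-2-[(1E,5R,7Z)-2,8-dimethyl-5-[2-(triethylsilyloxy)propan-2-yl]deca-1,7,9-trien-1-yl]-6-oxo-3,6-dihydro-2H-pyran-4-yl trifluoromethanesulfonate | FC(F)(F)S(=O)(=O)OC1=CC(=O)O[C@@H](C1)/C=C(\C)CC[C@H](C/C=C(/C)C=C)C(C)(C)O[Si](CC)(CC)CC
F6 | step 3 | ethyl (2Z,5R)-2-methyl-8-oxo-5-[2-(triethylsilyloxy)propan-2-yl]non-2-enoate | CCOC(=O)/C(C)=C\C[C@@H](CCC(C)=O)C(C)(C)O[Si](CC)(CC)CC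
F7 | step 3 | (2Z,5R)-2-methyl-5-[2-(triethylsilyloxy)propan-2-yl]non-2-ene-1,8-diol | OC/C(C)=C\C[C@@H](CCC(C)O)C(C)(C)O[Si](CC)(CC)CC
F8 | step 3 | (2Z,5R)-8-hydroxy-2-methyl-5-[2-(triethylsilyloxy)propan-2-yl]non-2-enal | O=C/C(C)=C\C[C@@H](CCC(C)O)C(C)(C)O[Si](CC)(CC)CC
F9 | step 3 | (5R,7Z)-8-methyl-5-[2-(triethylsilyloxy)propan-2-yl]deca-7,9-dien-2-ol | C=C/C(C)=C\C[C@@H](CCC(C)O)C(C)(C)O[Si](CC)(CC)CC
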